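The constants used here are invented, and the outcome is calculated.

If I followed one substrate to its end, it could leave in two ways: as side product, through a leak from the open intermediate, or as target, by meeting a second intermediate. So I asked which of two rates wins.

| flask | substrate | partner | capture agent | temperature | time | remark |
|---|---|---|---|---|---|---|
| eta | 0.30 M | 0.240 M (fed, over 12 h) | 0.0900 M | 20 °C | 2.5 d | all else is in the flask from the start; the feed brings no volume worth counting |
| delta | 0.30 M | 0.240 M (fed, over 50 h) | 0.0900 M | 20 °C | 2.5 d | all else is in the flask from the start; the feed brings no volume worth counting |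
| theta | 0.30 M | 0.240 M (in portions, 2, over 50 h) | 0.0900 M | 20 °C | 2.5 d | first portion at the start, last at 50 h |
| epsilon | 0.30 M | 0.240 M | 0.0900 M |  | 2.5 d | everything together at the start at 0 °C, warmed to 20 °C at 50 h |
| gamma | 0.30 M | 0.240 M | 0.0900 M | 20 °C | 2.5 d | everything together at the start |
| zeta | 0.30 M (fed, over 50 h) | 0.240 M | 0.0900 M |  | 2.5 d | the addition at 0 °C, then warmed to 20 °C; the feed brings no volume worth counting |

- the flask that comes out highest in amount of target, in percent of the substrate charged, or "all alike" when all lie within 1.5 percentage points (eta / delta / theta / epsilon / gamma / zeta / all alike)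
- target at the end, in percent of the substrate charged, eta
- target at the end, in percent of the substrate charged, delta
- target at the end, in percent of the substrate charged, theta
- target at the end, in percent of the substrate charged, epsilon
- target at the end, in percent of the substrate charged, gamma
- target at the end, in percent of the substrate charged, zeta

- where a step has two of a species, its rate is k times that concentration squared, and two are used at each turn
- at 20 °C the constants are as listed, elsewhere as the activation energies and enthalpies make them

    open intermediate → side product (k1 = 0.083 h⁻¹, Ea1 = 91.0 kJ mol⁻¹)
    substrate ⇌ open intermediate (K2 = 3.7, k2 = 0.54 h⁻¹, Ea2 = 85.0 kJ mol⁻¹, ΔH2 = −36.0 kJ mol⁻¹)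
    second intermediate + capture agent → trapped intermediate (k3 = 0.23 M⁻¹ h⁻¹, Ea3 = 67.0 kJ mol⁻¹)
    partner → second intermediate (k4 = 0.061 h⁻¹, Ea4 = 90.0 kJ mol⁻¹)
    open intermediate + second intermediate → target (k5 = 51 M⁻¹ h⁻¹, Ea5 = 57.0 kJ mol⁻¹)
    2 second intermediate → homo product (k6 = 0.90 M⁻¹ h⁻¹, Ea6 = 58.0 kJ mol⁻¹)
    (constants at 20 °C)

I treated substrate and open intermediate as one pool, with the open form holding 78.7% of it, so the pool's life against the leak was 15.3 h. I could use that equilibrium share because the relaxation half-life, 1.01 h in delta, is shorter than that life. At the charge, open intermediate takes up second intermediate at a pseudo-first-order 12.0 h⁻¹, far faster than the capture agent's 0.0207 h⁻¹. So while the pool lasted, I counted each delivered second intermediate as one target.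

Take x as the pool's fraction of the substrate charge. The partner charge is 0.800 of that charge and has a life of 16.4 h on its way to second intermediate. For delta, I took the delivery time as the feed time plus that life:

leak at the start = 0.0653 h⁻¹

delivery = 0.0120 h⁻¹

L = leak / delivery = 5.42

I called L the leak ratio. With delivery held steady, x reaches zero at pool life × ln(1 + L), and the target fraction is

y = ln(1 + L) / L

Delta gave 34.3%. Eta, with L = 2.32, gave 51.7%. Gamma, whose delivery time is the partner's life, had L = 1.34 and gave 63.5%, the highest of these. I did not reckon theta or the cold flasks.

The forecast also chose gamma, on the ground that “target equals second intermediate generated until the pool runs out”. It gave eta 48.9%, delta 28.6%, theta 37.3%, epsilon 43.3%, gamma 59.7% and zeta 43.6%. Its gamma figure is lower than mine, and so are its eta and delta figures.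

The simulation put gamma highest, with gamma 58.2%, eta 47.4%, zeta 43.4%, epsilon 43.3%, theta 36.2% and delta 27.4%, each inside the forecast's range. In gamma, substrate stood at 0% and open intermediate at 0% at the end, and 41.8% of the charge was side product.

Delta's leak ratio had given 34.3% against the flask's 27.4%, higher by 6.9 percentage points. The neighbour repeats delta at 45 °C. With the constants moved by their activation energies and enthalpy, the pool's life became 1.19 h and the partner's 0.901 h. So L rose to 53.3, and the same line gave 7.49%. The neighbour gave 5.38% of target, with side product at 94.6%.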